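**Retrosynthetic overview**

1. Feature (tetralin numbering: C1 carries the pendant ring C, C2 and C3 carry C9H2OH and C10H2OH, C4 is CH2, ring A is C4a–C8a with OMe on C6/C8 and OH on C7, ring B is the saturated ring): C1 is benzylic and para to the ring C hydroxyl, so it is a latent p-quinone methide carbon, and C9–C2–C3 is a latent enal whose β-carbon C3 can take nitromethane as C10.
2. Target ⇐ nitro aldehyde 15 by functional-group changes only (C9HO → CH2OH; C10H2NO2 → CO2H → CH2OH; C7 O-debenzylation).
3. 15 ⇐ quinone methide enal 12 + nitromethane in one amine-catalysed operation: C3–C10 by Michael addition, then C1–C2 by 1,6-addition. Ring B is the only ring made; rings A and C are bought as arenes.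
4. 12 ⇐ diarylmethane phenol 11 (Ag2O oxidation) ⇐ allylarene 9 + crotonaldehyde (cross-metathesis) ⇐ ring A aldehyde 4 + ring C aryllithium 7 (C1–ring C bond). The C7 oxygen stays benzylated so that only ring C can form a quinone methide.

Key step: step 8

Remark on the chemistry: quinone methide 12 is assumed to persist in dry CH2Cl2 long enough to be filtered and used at once as a solution; it is not stored.

**Step 1**
Reactants: 1 4-allyl-2,6-dimethoxyphenol (methoxyeugenol)
Product: 2 5-allyl-2-(benzyloxy)-1,3-dimethoxybenzene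
Conditions: BnBr, K2CO3, DMF, rt
Reagents that add atoms: benzyl bromide, BrCc1ccccc1
Why: Williamson ether synthesis on the phenoxide; the benzyl ether masks the C7 oxygen (para to C4a) so that only ring C can later become a quinone methide, and it is removed last by hydrogenolysis.

**Step 2**
Reactants: 2 5-allyl-2-(benzyloxy)-1,3-dimethoxybenzene
Product: 4 6-allyl-3-(benzyloxy)-2,4-dimethoxybenzaldehyde, via aryl iminium chloride 3 (not isolated)
Conditions: POCl3, DMF, 0 → 75 °C; then aq. NaOAc, rt
Reagents that add atoms: N,N-dimethylformamide, CN(C)C=O; water, O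
Why: Vilsmeier–Haack formylation of a 1,2,3-trialkoxybenzene whose two free positions are equivalent and each lie ortho to one methoxy group and para to the other, so the formyl carbon (the future C1) can only enter next to the allyl group, while the isolated terminal alkene is too weak a nucleophile for the chloroiminium ion.

**Step 3**
Reactants: 5 4-bromo-2,6-dimethoxyphenol
Product: 6 5-bromo-1,3-dimethoxy-2-[(4-methoxybenzyl)oxy]benzene
Conditions: PMBCl, K2CO3, DMF, 60 °C
Reagents that add atoms: 4-methoxybenzyl chloride, COc1ccc(CCl)cc1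
Why: Williamson ether synthesis; the 4-methoxybenzyl ether withstands n-BuLi and is later cleaved by the same acid that ionises the carbinol in step 5, leaving the ring A benzyl ether in place.

**Step 4**
Reactants: 6 5-bromo-1,3-dimethoxy-2-[(4-methoxybenzyl)oxy]benzene; 4 6-allyl-3-(benzyloxy)-2,4-dimethoxybenzaldehyde
Product: 8 [6-allyl-3-(benzyloxy)-2,4-dimethoxyphenyl]{3,5-dimethoxy-4-[(4-methoxybenzyl)oxy]phenyl}methanol (racemic), via aryllithium 7 (not isolated)
Conditions: n-BuLi, THF, −78 °C; then 4, −78 → 0 °C; H2O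
Reagents that add atoms: none
Why: Bromine–lithium exchange at −78 °C outruns any deprotonation and the aryllithium adds 1,2 to the aldehyde to join ring C to the future C1; the carbinol centre is racemic and is erased in step 5.

**Step 5**
Reactants: 8 [6-allyl-3-(benzyloxy)-2,4-dimethoxyphenyl]{3,5-dimethoxy-4-[(4-methoxybenzyl)oxy]phenyl}methanol
Product: 9 4-{[6-allyl-3-(benzyloxy)-2,4-dimethoxyphenyl]methyl}-2,6-dimethoxyphenol
Conditions: Et3SiH (5 equiv), TFA (10 equiv), CH2Cl2, 0 °C
Reagents that add atoms: none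
Why: Ionic hydrogenation, in which TFA ionises the doubly aryl-stabilised carbinol and Et3SiH delivers hydride to give the diarylmethane, while the same medium cleaves the PMB ether and the silane traps the 4-methoxybenzyl cation; the monosubstituted alkene and the benzyl ether are inert at 0 °C.

**Step 6**
Reactants: 9 4-{[6-allyl-3-(benzyloxy)-2,4-dimethoxyphenyl]methyl}-2,6-dimethoxyphenol; 10 (E)-but-2-enal (crotonaldehyde)
Product: 11 (E)-4-{4-(benzyloxy)-2-[(4-hydroxy-3,5-dimethoxyphenyl)methyl]-3,5-dimethoxyphenyl}but-2-enal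
Conditions: 10 (5 equiv), second-generation Hoveyda–Grubbs catalyst RuCl2(H2IMes)(=CH–C6H4-2-OiPr) (5 mol%), CH2Cl2, 40 °C
Reagents that add atoms: none
Why: Olefin cross-metathesis of a terminal allylarene with an enal partner should give the E-configured cross product selectively, and the ruthenium carbene tolerates the free phenol.

**Step 7**
Reactants: 11 (E)-4-{4-(benzyloxy)-2-[(4-hydroxy-3,5-dimethoxyphenyl)methyl]-3,5-dimethoxyphenyl}but-2-enal
Product: 12 4-({3-(benzyloxy)-2,4-dimethoxy-6-[(E)-4-oxobut-2-enyl]phenyl}methylidene)-2,6-dimethoxycyclohexa-2,5-dien-1-one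
Conditions: Ag2O (4 equiv), CH2Cl2, rt, dark; filtered through Celite and used at once as the solution
Reagents that add atoms: none
Why: Two-electron oxidation of a 4-benzyl-2,6-dimethoxyphenol to its p-quinone methide with Ag2O is a known neutral, anhydrous reaction that turns C1 into the quinone methide carbon; ring A cannot react likewise because its C7 oxygen is benzylated, and the enal is not attacked in the absence of base and water.

**Step 8**
Reactants: 12 4-({3-(benzyloxy)-2,4-dimethoxy-6-[(E)-4-oxobut-2-enyl]phenyl}methylidene)-2,6-dimethoxycyclohexa-2,5-dien-1-one; 13 nitromethane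
Product: 15 (1S,2R,3R)-7-(benzyloxy)-1-(4-hydroxy-3,5-dimethoxyphenyl)-6,8-dimethoxy-3-(nitromethyl)-1,2,3,4-tetrahydronaphthalene-2-carbaldehyde, via Michael-adduct enamine 14 (not isolated)
Conditions: 13 (10 equiv), (S)-2-[diphenyl(trimethylsilyloxy)methyl]pyrrolidine (20 mol%), PhCO2H (20 mol%), CH2Cl2 (no alcohol solvent), 0 °C → rt
Reagents that add atoms: none
Why: Proposed new method: the (S)-amine condenses with the enal of 12 to an E-iminium ion, nitronate adds to C3 on the face away from the CPh2OSiMe3 group (C3–C10), and the resulting enamine 14 attacks the quinone methide carbon C1 through C2 (C1–C2), after which hydrolysis releases 15 and the catalyst. The closest known reactions are the diarylprolinol silyl ether-catalysed Michael addition of nitromethane to enals and the enamine 1,6-addition of aldehydes to p-quinone methides, joined here as an iminium–enamine cascade. Ring B closes in a 6-exo-trig 1,6-addition driven by rearomatisation of ring C. C3 is set by the catalyst (the (S)-catalyst should give 3R, the same facial sense as in the known nitromethane additions), C1 by a chair-like closure that keeps the C3 nitromethyl arm and ring C pseudo-equatorial and hence cis, and C2 by equilibration of the epimerisable formyl centre to the equatorial position trans to both neighbours, whichever enamine face reacts first. The step needs nitronate to choose the cationic iminium carbon C3 over the neutral, twisted quinone methide carbon C1, and needs Michael addition to outrun deprotonation at C4 to the dienamine; the far higher electrophilicity of the iminium ion, the excess of nitromethane and the acid co-catalyst should secure both.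

**Step 9**
Reactants: 15 (1S,2R,3R)-7-(benzyloxy)-1-(4-hydroxy-3,5-dimethoxyphenyl)-6,8-dimethoxy-3-(nitromethyl)-1,2,3,4-tetrahydronaphthalene-2-carbaldehyde
Product: 16 [(1S,2R,3R)-7-(benzyloxy)-1-(4-hydroxy-3,5-dimethoxyphenyl)-6,8-dimethoxy-3-(nitromethyl)-1,2,3,4-tetrahydronaphthalen-2-yl]methanol
Conditions: NaBH4, MeOH/CH2Cl2, 0 °C
Reagents that add atoms: none
Why: Chemoselective borohydride 1,2-reduction of the aldehyde leaves the nitro group untouched and removes the only epimerisable centre, so the trans,trans triad is fixed.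

**Step 10**
Reactants: 16 [(1S,2R,3R)-7-(benzyloxy)-1-(4-hydroxy-3,5-dimethoxyphenyl)-6,8-dimethoxy-3-(nitromethyl)-1,2,3,4-tetrahydronaphthalen-2-yl]methanol
Product: 17 [(1S,2R,3R)-1-(4-acetoxy-3,5-dimethoxyphenyl)-7-(benzyloxy)-6,8-dimethoxy-3-(nitromethyl)-1,2,3,4-tetrahydronaphthalen-2-yl]methyl acetate
Conditions: Ac2O, pyridine, rt
Reagents that add atoms: acetic anhydride, CC(=O)OC(C)=O
Why: Acylation of the phenol and the primary alcohol under conditions too weakly basic to deprotonate the nitroalkane; the aryl acetate lowers the electron density of ring C and the alkyl acetate blocks the C9 hydroxyl, so neither interferes with the nitrosating medium of step 11.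

**Step 11**
Reactants: 17 [(1S,2R,3R)-1-(4-acetoxy-3,5-dimethoxyphenyl)-7-(benzyloxy)-6,8-dimethoxy-3-(nitromethyl)-1,2,3,4-tetrahydronaphthalen-2-yl]methyl acetate
Product: 18 (2R,3R,4S)-3-(acetoxymethyl)-4-(4-acetoxy-3,5-dimethoxyphenyl)-6-(benzyloxy)-5,7-dimethoxy-1,2,3,4-tetrahydronaphthalene-2-carboxylic acid (the C10 acid; 1S,2R,3R in target numbering)
Conditions: NaNO2 (3 equiv), AcOH (10 equiv), DMSO, 35 °C
Reagents that add atoms: sodium nitrite, [Na+].[O-]N=O
Why: Oxidative Nef-type conversion of a primary nitroalkane into a carboxylic acid (nitrosation of the aci-nitro tautomer and breakdown with loss of nitrogen oxides) acts at C10 only, and the weakly acidic medium offers no pathway for epimerisation at C3.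

**Step 12**
Reactants: 18 (2R,3R,4S)-3-(acetoxymethyl)-4-(4-acetoxy-3,5-dimethoxyphenyl)-6-(benzyloxy)-5,7-dimethoxy-1,2,3,4-tetrahydronaphthalene-2-carboxylic acid
Product: 19 [(1S,2R,3R)-7-(benzyloxy)-1-(4-hydroxy-3,5-dimethoxyphenyl)-6,8-dimethoxy-1,2,3,4-tetrahydronaphthalene-2,3-diyl]dimethanol
Conditions: LiAlH4 (excess), THF, 0 °C → reflux; aq. potassium sodium tartrate work-up
Reagents that add atoms: none
Why: Hydride reduction takes the carboxylic acid to the C10 primary alcohol and cleaves both acetates in the same operation, while the benzyl ether and the three stereocentres are not affected.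

**Step 13**
Reactants: 19 [(1S,2R,3R)-7-(benzyloxy)-1-(4-hydroxy-3,5-dimethoxyphenyl)-6,8-dimethoxy-1,2,3,4-tetrahydronaphthalene-2,3-diyl]dimethanol
Product: 20 [(1S,2R,3R)-7-hydroxy-1-(4-hydroxy-3,5-dimethoxyphenyl)-6,8-dimethoxy-1,2,3,4-tetrahydronaphthalene-2,3-diyl]dimethanol (CNP0153696.1)
Conditions: H2 (1 atm), 10% Pd/C, MeOH/EtOAc, rt
Reagents that add atoms: none
Why: Heterogeneous hydrogenolysis of the aryl benzyl ether frees the C7 phenol; the molecule holds no other reducible or hydrogenolysable group and no stereocentre carries a benzylic oxygen.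

**Compound list**

1 | 4-allyl-2,6-dimethoxyphenol (methoxyeugenol) | C=CCc1cc(OC)c(O)c(OC)c1 | starting material
2 | 5-allyl-2-(benzyloxy)-1,3-dimethoxybenzene | C=CCc1cc(OC)c(OCc2ccccc2)c(OC)c1 | intermediate
3 | N-{[6-allyl-3-(benzyloxy)-2,4-dimethoxyphenyl]methylidene}-N-methylmethanaminium chloride | C=CCc1cc(OC)c(OCc2ccccc2)c(OC)c1C=[N+](C)C.[Cl-] | intermediate (not isolated)
4 | 6-allyl-3-(benzyloxy)-2,4-dimethoxybenzaldehyde | C=CCc1cc(OC)c(OCc2ccccc2)c(OC)c1C=O | intermediate
5 | 4-bromo-2,6-dimethoxyphenol | COc1cc(Br)cc(OC)c1O | starting material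
6 | 5-bromo-1,3-dimethoxy-2-[(4-methoxybenzyl)oxy]benzene | COc1ccc(COc2c(OC)cc(Br)cc2OC)cc1 | intermediate
7 | {3,5-dimethoxy-4-[(4-methoxybenzyl)oxy]phenyl}lithium | [Li]c1cc(OC)c(OCc2ccc(OC)cc2)c(OC)c1 | intermediate (not isolated)
8 | [6-allyl-3-(benzyloxy)-2,4-dimethoxyphenyl]{3,5-dimethoxy-4-[(4-methoxybenzyl)oxy]phenyl}methanol, racemic | C=CCc1cc(OC)c(OCc2ccccc2)c(OC)c1C(O)c1cc(OC)c(OCc2ccc(OC)cc2)c(OC)c1 | intermediate
9 | 4-{[6-allyl-3-(benzyloxy)-2,4-dimethoxyphenyl]methyl}-2,6-dimethoxyphenol | C=CCc1cc(OC)c(OCc2ccccc2)c(OC)c1Cc1cc(OC)c(O)c(OC)c1 | intermediate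
10 | (E)-but-2-enal (crotonaldehyde) | C/C=C/C=O | starting material
11 | (E)-4-{4-(benzyloxy)-2-[(4-hydroxy-3,5-dimethoxyphenyl)methyl]-3,5-dimethoxyphenyl}but-2-enal | O=C/C=C/Cc1cc(OC)c(OCc2ccccc2)c(OC)c1Cc1cc(OC)c(O)c(OC)c1 | intermediate
12 | 4-({3-(benzyloxy)-2,4-dimethoxy-6-[(E)-4-oxobut-2-enyl]phenyl}methylidene)-2,6-dimethoxycyclohexa-2,5-dien-1-one | COC1=CC(=Cc2c(C/C=C/C=O)cc(OC)c(OCc3ccccc3)c2OC)C=C(OC)C1=O | intermediate
13 | nitromethane | C[N+](=O)[O-] | starting material
14 | E-enamine of the (3R) Michael adduct with the (S)-catalyst, quinone methide intact (C3 carries CH2NO2; C9=C2 is the enamine double bond) | COC1=CC(=Cc2c(C[C@@H](C[N+](=O)[O-])/C=C/N3CCC[C@H]3C(c3ccccc3)(c3ccccc3)O[Si](C)(C)C)cc(OC)c(OCc3ccccc3)c2OC)C=C(OC)C1=O | intermediate (not isolated)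
15 | (1S,2R,3R)-7-(benzyloxy)-1-(4-hydroxy-3,5-dimethoxyphenyl)-6,8-dimethoxy-3-(nitromethyl)-1,2,3,4-tetrahydronaphthalene-2-carbaldehyde (all-trans) | COc1cc([C@H]2c3c(cc(OC)c(OCc4ccccc4)c3OC)C[C@@H](C[N+](=O)[O-])[C@@H]2C=O)cc(OC)c1O | intermediate
16 | [(1S,2R,3R)-7-(benzyloxy)-1-(4-hydroxy-3,5-dimethoxyphenyl)-6,8-dimethoxy-3-(nitromethyl)-1,2,3,4-tetrahydronaphthalen-2-yl]methanol | COc1cc([C@H]2c3c(cc(OC)c(OCc4ccccc4)c3OC)C[C@@H](C[N+](=O)[O-])[C@@H]2CO)cc(OC)c1O | intermediate
17 | [(1S,2R,3R)-1-(4-acetoxy-3,5-dimethoxyphenyl)-7-(benzyloxy)-6,8-dimethoxy-3-(nitromethyl)-1,2,3,4-tetrahydronaphthalen-2-yl]methyl acetate | COc1cc([C@H]2c3c(cc(OC)c(OCc4ccccc4)c3OC)C[C@@H](C[N+](=O)[O-])[C@@H]2COC(C)=O)cc(OC)c1OC(C)=O | intermediate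
18 | (2R,3R,4S)-3-(acetoxymethyl)-4-(4-acetoxy-3,5-dimethoxyphenyl)-6-(benzyloxy)-5,7-dimethoxy-1,2,3,4-tetrahydronaphthalene-2-carboxylic acid | COc1cc([C@H]2c3c(cc(OC)c(OCc4ccccc4)c3OC)C[C@@H](C(=O)O)[C@@H]2COC(C)=O)cc(OC)c1OC(C)=O | intermediate
19 | [(1S,2R,3R)-7-(benzyloxy)-1-(4-hydroxy-3,5-dimethoxyphenyl)-6,8-dimethoxy-1,2,3,4-tetrahydronaphthalene-2,3-diyl]dimethanol | COc1cc([C@H]2c3c(cc(OC)c(OCc4ccccc4)c3OC)C[C@@H](CO)[C@@H]2CO)cc(OC)c1O | intermediate
20 | [(1S,2R,3R)-7-hydroxy-1-(4-hydroxy-3,5-dimethoxyphenyl)-6,8-dimethoxy-1,2,3,4-tetrahydronaphthalene-2,3-diyl]dimethanol (CNP0153696.1) | COc1cc([C@H]2c3c(cc(OC)c(O)c3OC)C[C@@H](CO)[C@@H]2CO)cc(OC)c1O | target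

**Step count and risks**

Total: 13 steps. Longest linear sequence: 12 steps (steps 1, 2 and 4–13, from methoxyeugenol 1).

Steps most likely to fail:

1. Step 8 (the proposed cascade). Three things may go wrong. The iminium ion may be deprotonated at C4 to the dienamine, which either moves the double bond into conjugation with ring A or closes onto C1 without nitromethane. Nitronate or the amine catalyst may add to C1 of the quinone methide. Facial control at C1 during closure may be weak. The fallback runs the same bond formations one at a time by known reactions, setting out from 11 and returning at 15. Enal 11 is treated with nitromethane 13, the same (S)-catalyst and PhCO2H in MeOH, the established protic conditions for nitromethane addition to enals, to give (3R)-3-({4-(benzyloxy)-2-[(4-hydroxy-3,5-dimethoxyphenyl)methyl]-3,5-dimethoxyphenyl}methyl)-4-nitrobutanal F1. Ag2O in CH2Cl2 then oxidises the phenol to 4-({3-(benzyloxy)-2,4-dimethoxy-6-[(2R)-2-(nitromethyl)-4-oxobutyl]phenyl}methylidene)-2,6-dimethoxycyclohexa-2,5-dien-1-one F2. A catalytic secondary amine (pyrrolidine/AcOH, or either enantiomer of the prolinol silyl ether if the C1 outcome needs tuning) closes ring B by intramolecular enamine 1,6-addition to give 15. In this order enal and quinone methide are never present together, so the chemoselectivity question does not arise and the Michael step runs under its proven conditions.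

2. Step 7. The phenoxyl radical may couple or be over-oxidised instead of disproportionating cleanly to the quinone methide, and 12 may be lost on handling. The fallback is non-oxidative, setting out from 8 and returning at 12. Carbinol 8 is cross-metathesised with crotonaldehyde 10 under the conditions of step 6 to give (E)-4-[4-(benzyloxy)-2-(hydroxy{3,5-dimethoxy-4-[(4-methoxybenzyl)oxy]phenyl}methyl)-3,5-dimethoxyphenyl]but-2-enal F3 (racemic). Brief treatment with TFA and anisole in CH2Cl2 at 0 °C removes the PMB group, with anisole taking up the 4-methoxybenzyl cation, and ionises the carbinol to the 4-hydroxybenzhydryl cation. Pouring into cold aqueous NaHCO3 removes the phenolic proton and should give 12 by dehydration.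

3. Step 11. The nitrosating medium may nitrosate or oxidise the electron-rich rings, or the nitrosated intermediate may not break down fully to the acid. The fallback uses reductive instead of oxidative Nef chemistry, setting out from 16 and returning at 19, so steps 10 to 12 are bypassed. The sodium nitronate of 16 (NaOMe, MeOH) is added to buffered aqueous TiCl3 (NH4OAc), which reduces it to the imine and, after hydrolysis, to the C10 aldehyde. This closes onto the C9 hydroxyl as the lactol 6-(benzyloxy)-4-(4-hydroxy-3,5-dimethoxyphenyl)-5,7-dimethoxy-1,3,3a,4,9,9a-hexahydronaphtho[2,3-c]furan-1-ol F4 (ring centres as in 16, both anomers). NaBH4 in MeOH reduces the lactol through its open form to diol 19.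

**Further compounds**

F1 | step 8 | (3R)-3-({4-(benzyloxy)-2-[(4-hydroxy-3,5-dimethoxyphenyl)methyl]-3,5-dimethoxyphenyl}methyl)-4-nitrobutanal | COc1cc(Cc2c(C[C@@H](C[N+](=O)[O-])CC=O)cc(OC)c(OCc3ccccc3)c2OC)cc(OC)c1O
F2 | step 8 | 4-({3-(benzyloxy)-2,4-dimethoxy-6-[(2R)-2-(nitromethyl)-4-oxobutyl]phenyl}methylidene)-2,6-dimethoxycyclohexa-2,5-dien-1-one | COC1=CC(=Cc2c(C[C@@H](C[N+](=O)[O-])CC=O)cc(OC)c(OCc3ccccc3)c2OC)C=C(OC)C1=O
F3 | step 7 | (E)-4-[4-(benzyloxy)-2-(hydroxy{3,5-dimethoxy-4-[(4-methoxybenzyl)oxy]phenyl}methyl)-3,5-dimethoxyphenyl]but-2-enal, racemic | O=C/C=C/Cc1cc(OC)c(OCc2ccccc2)c(OC)c1C(O)c1cc(OC)c(OCc2ccc(OC)cc2)c(OC)c1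
F4 | step 11 | 6-(benzyloxy)-4-(4-hydroxy-3,5-dimethoxyphenyl)-5,7-dimethoxy-1,3,3a,4,9,9a-hexahydronaphtho[2,3-c]furan-1-ol, ring centres as in 16, both anomers | COc1cc([C@H]2c3c(cc(OC)c(OCc4ccccc4)c3OC)C[C@@H](C(O)O5)[C@@H]2C5)cc(OC)c1O
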